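Ring A of the flavone is a 5,8-hydroquinone carrying C7–OMe and C6–H, fused through C4a–C8a to pyranone ring C. Its C5–C6–C7–C8 unit maps onto methyl semisquarate. Ring A is therefore disconnected to a 4-hydroxycyclobutenone bound through its carbinol carbon (future C8) to the oxygen-flanked CH carbon (future C8a) of a 2-aryl-3-methoxy-4-pyranone. Heating this adduct opens the four-membered ring to a dienylketene, which closes onto the neighbouring pyranone CH (C4a–C5 bond) and tautomerizes. One operation thus delivers the unprotected target with all four ring A substituents in place. The pyranone comes from furan and 2,3,4-trimethoxybenzaldehyde by Achmatowicz ring expansion.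

Key step: step 10

Remark on the chemistry: every stereocentre created on the way (carbinol, acetal, epoxide, cyclobutenone carbinol, ring-fusion CH) forms without control as a racemate or diastereomer mixture and disappears on aromatization; only the ketene double bond carries a descriptor.

Step 1
Reactants: 1 furan; 2 2,3,4-trimethoxybenzaldehyde
Product: 4 furan-2-yl(2,3,4-trimethoxyphenyl)methanol (racemic), via 2-furyllithium 3 (not isolated)
Conditions: n-BuLi, THF, 0 °C; then 2, −78 °C to rt; aq. NH4Cl
Reagents that add atoms: none
Why: Furan is lithiated at C2 by n-BuLi (α-lithiation) and the 2-furyllithium adds 1,2 to the aldehyde; the new carbinol stereocentre forms racemic and is not needed later.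

Step 2
Reactants: 4 furan-2-yl(2,3,4-trimethoxyphenyl)methanol
Product: 5 6-hydroxy-2-(2,3,4-trimethoxyphenyl)-2H-pyran-3(6H)-one (racemic anomer mixture)
Conditions: t-BuOOH, VO(acac)2 (cat.), CH2Cl2, 0 °C to rt
Reagents that add atoms: tert-butyl hydroperoxide CC(C)(C)OO
Why: Achmatowicz rearrangement: hydroxyl-directed vanadium-peroxide oxidation of the furan opens it to the cis-enedione, which the carbinol oxygen closes to the pyranone hemiacetal under neutral, halogen-free conditions that spare the electron-rich arene; the anomeric centre forms as an inconsequential mixture.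

Step 3
Reactants: 5 6-hydroxy-2-(2,3,4-trimethoxyphenyl)-2H-pyran-3(6H)-one
Product: 6 6-methoxy-2-(2,3,4-trimethoxyphenyl)-2H-pyran-3(6H)-one (racemic cis/trans mixture)
Conditions: HC(OMe)3, BF3·OEt2 (cat.), CH2Cl2, 0 °C
Reagents that add atoms: trimethyl orthoformate COC(OC)OC
Why: Acid-catalysed acetalization through the ring oxocarbenium ion caps the base-labile hemiacetal as its methyl acetal before the basic epoxidation; the anomer mixture is inconsequential.

Step 4
Reactants: 6 6-methoxy-2-(2,3,4-trimethoxyphenyl)-2H-pyran-3(6H)-one
Product: 7 2-methoxy-4-(2,3,4-trimethoxyphenyl)-3,7-dioxabicyclo[4.1.0]heptan-5-one (the 4,5-epoxide of 6; racemic diastereomer mixture)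
Conditions: 30% H2O2, NaOH (cat.), MeOH, 0 °C
Reagents that add atoms: hydrogen peroxide OO
Why: Weitz–Scheffer nucleophilic epoxidation: hydroperoxide adds conjugately to the enone and the enolate closes the oxirane, mainly anti to the acetal methoxy group, and every diastereomer converges on the same aromatic product in step 5.

Step 5
Reactants: 7 2-methoxy-4-(2,3,4-trimethoxyphenyl)-3,7-dioxabicyclo[4.1.0]heptan-5-one
Product: 8 3-hydroxy-2-(2,3,4-trimethoxyphenyl)-4H-pyran-4-one
Conditions: 2 M H2SO4, dioxane, 90 °C
Reagents that add atoms: none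
Why: Acid-mediated epoxy-ketone rearrangement to the 3,4-dione, then enolization and elimination of methanol from the acetal carbon, is the maltol-type sequence driven by formation of the aromatic γ-pyrone, and it erases all sp3 stereocentres.

Step 6
Reactants: 8 3-hydroxy-2-(2,3,4-trimethoxyphenyl)-4H-pyran-4-one
Product: 9 3-methoxy-2-(2,3,4-trimethoxyphenyl)-4H-pyran-4-one
Conditions: MeI, K2CO3, acetone, reflux
Reagents that add atoms: iodomethane CI
Why: Williamson O-methylation of the acidic enolic 3-hydroxyl installs the C3 methoxy group of the target and removes the proton that would quench the base in step 9.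

Step 7
Reactants: 10 dimethyl squarate (3,4-dimethoxycyclobut-3-ene-1,2-dione)
Product: 11 4-hydroxy-2,3-dimethoxycyclobut-2-en-1-one (racemic, used crude)
Conditions: LiAlH(Ot-Bu)3 (1.05 equiv), THF, −78 to 0 °C; H2O work-up
Reagents that add atoms: none
Why: Chemoselective 1,2-hydride reduction: the bulky, mild aluminate reduces one squarate carbonyl and stops at the aluminium alkoxide; the carbinol centre is racemic and is destroyed in step 8.

Step 8
Reactants: 11 4-hydroxy-2,3-dimethoxycyclobut-2-en-1-one
Product: 12 3-methoxycyclobut-3-ene-1,2-dione (methyl semisquarate)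
Conditions: conc. HCl (cat.), CH2Cl2, rt
Reagents that add atoms: none
Why: Acid-catalysed 1,3-carbonyl transposition: ionization of the allylic carbinol gives a methoxy-stabilized cyclobutenyl cation, water adds at the distal methoxy-bearing carbon and the hemiketal expels methanol, the standard conversion of squarate adducts into cyclobutenediones.

Step 9
Reactants: 9 3-methoxy-2-(2,3,4-trimethoxyphenyl)-4H-pyran-4-one; 12 3-methoxycyclobut-3-ene-1,2-dione
Product: 14 4-hydroxy-3-methoxy-4-[5-methoxy-4-oxo-6-(2,3,4-trimethoxyphenyl)-4H-pyran-2-yl]cyclobut-2-en-1-one (racemic), via 6-lithiopyranone 13 (not isolated)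
Conditions: LiTMP (from 2,2,6,6-tetramethylpiperidine and n-BuLi), THF, −78 °C, short time; cannulate into 12 (1.3 equiv), THF, −78 °C; aq. NH4Cl at −78 °C
Reagents that add atoms: none
Why: The non-nucleophilic amide removes the most acidic sp2 C–H, the one next to the ring oxygen (as in C2 lithiation of chromones), and the vinyllithium adds 1,2 to the ketone-type carbonyl of 12 (the other carbonyl is a deactivated vinylogous ester), which fixes the later 7-methoxy pattern; the new carbinol centre is racemic and vanishes in step 10.

Step 10
Reactants: 14 4-hydroxy-3-methoxy-4-[5-methoxy-4-oxo-6-(2,3,4-trimethoxyphenyl)-4H-pyran-2-yl]cyclobut-2-en-1-one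
Product: 17 target flavone 5,8-dihydroxy-3,7-dimethoxy-2-(2,3,4-trimethoxyphenyl)-4H-chromen-4-one, via dienylketene 15 (not isolated), via ring-fusion dienone 16 (not isolated)
Conditions: degassed toluene, 110 °C, argon; work-up under argon
Reagents that add atoms: none
Why: Moore-type ring expansion: conrotatory 4π opening of the cyclobutenone C(=O)–C(OH) bond gives dienylketene 15, whose ketene carbon closes by thermal 6π electrocyclization onto the adjacent pyranone CH, and dienone 16 tautomerizes to the aromatic hydroquinone. The closest known reactions are the thermal rearrangements of 4-alkenyl-, 4-aryl- and 4-heteroaryl-4-hydroxycyclobutenones to annulated hydroquinones, and the enol-ether-like C5=C6 bond of the pyranone is a π partner of this kind, its CH carbon being nucleophilic toward the ketene. Ring A is closed by a disrotatory 6π electrocyclization that forms the C4a–C5 bond, the C8–C8a bond being in place from step 9. No stereocentre survives, because the ring-fusion CH of 16 is lost on enolization. The step needs the pyranonyl group to rotate inward toward the ketene, which the strong preference of the hydroxyl donor for outward rotation secures, and it needs a single closure site, which is guaranteed because the other neighbour of the attachment carbon is the ring oxygen. The new 5-hydroxyl is held by a hydrogen bond to the C4 carbonyl, and exclusion of air keeps the hydroquinone from oxidizing.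

Compound list
1 | furan | c1ccoc1 | starting material
2 | 2,3,4-trimethoxybenzaldehyde | COc1ccc(C=O)c(OC)c1OC | starting material
3 | 2-furyllithium | [Li]c1ccco1 | intermediate
4 | furan-2-yl(2,3,4-trimethoxyphenyl)methanol (racemic) | COc1ccc(C(O)c2ccco2)c(OC)c1OC | intermediate
5 | 6-hydroxy-2-(2,3,4-trimethoxyphenyl)-2H-pyran-3(6H)-one (racemic anomer mixture) | COc1ccc(C2OC(O)C=CC2=O)c(OC)c1OC | intermediate
6 | 6-methoxy-2-(2,3,4-trimethoxyphenyl)-2H-pyran-3(6H)-one (racemic cis/trans mixture) | COc1ccc(C2OC(OC)C=CC2=O)c(OC)c1OC | intermediate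
7 | 2-methoxy-4-(2,3,4-trimethoxyphenyl)-3,7-dioxabicyclo[4.1.0]heptan-5-one (racemic diastereomer mixture) | COc1ccc(C2OC(OC)C3OC3C2=O)c(OC)c1OC | intermediate
8 | 3-hydroxy-2-(2,3,4-trimethoxyphenyl)-4H-pyran-4-one | COc1ccc(-c2occc(=O)c2O)c(OC)c1OC | intermediate
9 | 3-methoxy-2-(2,3,4-trimethoxyphenyl)-4H-pyran-4-one | COc1ccc(-c2occc(=O)c2OC)c(OC)c1OC | intermediate
10 | dimethyl squarate | COC1=C(OC)C(=O)C1=O | starting material
11 | 4-hydroxy-2,3-dimethoxycyclobut-2-en-1-one (racemic) | COC1=C(OC)C(O)C1=O | intermediate
12 | 3-methoxycyclobut-3-ene-1,2-dione (methyl semisquarate) | COC1=CC(=O)C1=O | intermediate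
13 | 6-lithio-3-methoxy-2-(2,3,4-trimethoxyphenyl)-4H-pyran-4-one | COc1ccc(-c2oc([Li])cc(=O)c2OC)c(OC)c1OC | intermediate
14 | 4-hydroxy-3-methoxy-4-[5-methoxy-4-oxo-6-(2,3,4-trimethoxyphenyl)-4H-pyran-2-yl]cyclobut-2-en-1-one (racemic) | COc1ccc(-c2oc(C3(O)C(OC)=CC3=O)cc(=O)c2OC)c(OC)c1OC | intermediate
15 | (3Z)-4-hydroxy-3-methoxy-4-[5-methoxy-4-oxo-6-(2,3,4-trimethoxyphenyl)-4H-pyran-2-yl]buta-1,3-dien-1-one (dienylketene, pyranonyl cis to the ketenyl group) | COc1ccc(-c2oc(/C(O)=C(\C=C=O)OC)cc(=O)c2OC)c(OC)c1OC | intermediate
16 | 8-hydroxy-3,7-dimethoxy-2-(2,3,4-trimethoxyphenyl)-4aH-chromene-4,5-dione (racemic at C4a) | COc1ccc(C2=C(OC)C(=O)C3C(=O)C=C(OC)C(O)=C3O2)c(OC)c1OC | intermediate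
17 | 5,8-dihydroxy-3,7-dimethoxy-2-(2,3,4-trimethoxyphenyl)-4H-chromen-4-one (5,8-dihydroxy-3,7,2',3',4'-pentamethoxyflavone) | COc1ccc(-c2oc3c(O)c(OC)cc(O)c3c(=O)c2OC)c(OC)c1OC | target

Total step count: 10. Longest linear sequence: 8 steps (steps 1 to 6, then 9 and 10); the squarate branch (steps 7 and 8) joins at step 9.

Steps most likely to fail

Step 9. The short-lived 6-lithiopyranone may decompose or exchange protons before capture, and proton transfer from the semisquarate or attack at its vinylogous ester carbon may erode the 1,2-addition. The fallback sets out from compound 9 and returns at compound 14. Zincation of the same C–H with TMPZnCl·LiCl in THF at 25 °C should give the thermally robust chloro(pyranonyl)zinc F1. Iodine converts it into the isolable 6-iodo-3-methoxy-2-(2,3,4-trimethoxyphenyl)-4H-pyran-4-one F2, on which the site of metalation can be confirmed. Iodine–magnesium exchange with i-PrMgCl·LiCl at −40 °C then gives the chloro(pyranonyl)magnesium F3, a milder and longer-lived nucleophile. F3 is added to 12 at −78 °C and quenched with aq. NH4Cl to give 14.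

Step 10. The dienylketene may be diverted by the free hydroxyl or by adventitious nucleophiles, and the emerging electron-rich hydroquinone may be lost to air oxidation during prolonged heating. The fallback sets out from compound 14 and returns at compound 17. Silylation with Et3SiOTf and 2,6-lutidine in CH2Cl2 at −78 °C gives the triethylsilyl ether F4, in which the oxygen substituent still rotates outward but can no longer trap the ketene. Thermolysis in degassed toluene then gives the air-stable 5-hydroxy-8-(triethylsilyloxy)flavone F5. HF·pyridine in THF at 0 °C under argon releases 17.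

Step 4. Base-triggered enolization at the doubly activated C2–H and ring degradation may compete with conjugate addition of hydroperoxide. The fallback sets out from compound 6 and returns at compound 8, bypassing 7. Neutral dihydroxylation of the enone with OsO4 (cat.) and N-methylmorpholine N-oxide in acetone/H2O gives the 4,5-dihydroxy-6-methoxy-2-(2,3,4-trimethoxyphenyl)oxan-3-one F6. Warm 2 M H2SO4 in dioxane then dehydrates the β-hydroxy ketone and eliminates methanol to give 8.

Further compounds
F1 | step 9 | chloro[5-methoxy-4-oxo-6-(2,3,4-trimethoxyphenyl)-4H-pyran-2-yl]zinc | COc1ccc(-c2oc([Zn]Cl)cc(=O)c2OC)c(OC)c1OC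
F2 | step 9 | 6-iodo-3-methoxy-2-(2,3,4-trimethoxyphenyl)-4H-pyran-4-one | COc1ccc(-c2oc(I)cc(=O)c2OC)c(OC)c1OC
F3 | step 9 | chloro[5-methoxy-4-oxo-6-(2,3,4-trimethoxyphenyl)-4H-pyran-2-yl]magnesium | COc1ccc(-c2oc([Mg]Cl)cc(=O)c2OC)c(OC)c1OC
F4 | step 10 | 3-methoxy-4-[5-methoxy-4-oxo-6-(2,3,4-trimethoxyphenyl)-4H-pyran-2-yl]-4-(triethylsilyloxy)cyclobut-2-en-1-one (racemic) | COc1ccc(-c2oc(C3(O[Si](CC)(CC)CC)C(OC)=CC3=O)cc(=O)c2OC)c(OC)c1OC
F5 | step 10 | 5-hydroxy-3,7-dimethoxy-8-(triethylsilyloxy)-2-(2,3,4-trimethoxyphenyl)-4H-chromen-4-one | COc1ccc(-c2oc3c(O[Si](CC)(CC)CC)c(OC)cc(O)c3c(=O)c2OC)c(OC)c1OC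
F6 | step 4 | 4,5-dihydroxy-6-methoxy-2-(2,3,4-trimethoxyphenyl)oxan-3-one (racemic diastereomer mixture) | COc1ccc(C2OC(OC)C(O)C(O)C2=O)c(OC)c1OC
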